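**Plan**

1. Retrosynthesis: the oxirane is opened to the (4R,5S)-diol and that to the (4Z)-alkene; then C4=C5 is cut (ring-closing metathesis), then C7–C8 (Ni/Cr coupling), C1–C2 (Weinreb ketone synthesis), and in the butenolide C7–I, C11–C13, O6–C12 (halo-aldol and lactonisation) and C6–C7 (alkynylation).
2. Enabling feature: C4–C5 is the one C–C bond shared by the oxirane and the ten-membered carbocycle. C5 hangs on the γ-carbon C6 of the butenolide and C4 carries only CH3 and the C3 methylene, so both ends can be terminal alkenes joined by a neutral event that spares the acidic H-6 and the allylic leaving groups on C6, C8 and C13. A ten-membered ring should close to the Z-alkene, so the trans-oxirane is made by syn-dihydroxylation and inversion at C5.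
3. Forward: (R)-citramalic acid gives the C8–C10/C1–C4 aldehyde 8; acrolein and methyl propiolate give the iodobutenolide 15 (C5–C7, C11–C13); the two are joined at C7–C8, the esters on C8 and C10 are added, the carbocycle is closed at C4=C5, and the oxirane is made last.
4. Stereochemistry: C10 from (R)-citramalic acid; C6 from the zinc–ProPhenol alkynylation; C8 from the ligand-controlled Ni/Cr addition; C4 and C5 from ligand-directed osmylation of the Z-alkene and SN2 closure at C5.

Key step: step 12

Remark: positions are given in germacrane numbering (C1 ketone, C4–C5 oxirane, C6 lactone carbon, C7=C11, C12 lactone carbonyl, C13 acetoxymethyl, C14 and C15 methyl groups); the target is (4R,5R,6S,8S,10R), and each chiral ligand is specified by the face it delivers to.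

**Route**

Step 1
Reactants: 1 (R)-citramalic acid [(2R)-2-hydroxy-2-methylbutanedioic acid]
Product: 2 (R)-2-(2,2,4-trimethyl-5-oxo-1,3-dioxolan-4-yl)acetic acid
Conditions: Me2C(OMe)2, PPTS (cat.), CH2Cl2, rt
Reagents that add atoms: 2,2-dimethoxypropane, COC(C)(C)OC
Why: Acid-catalysed ketal exchange closes the five-membered 1,3-dioxolan-4-one on the α-hydroxy acid unit only (dioxolanone formation), which differentiates the two carboxyl groups and leaves the quaternary C10 centre of the chiral pool acid untouched.

Step 2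
Reactants: 2 (R)-2-(2,2,4-trimethyl-5-oxo-1,3-dioxolan-4-yl)acetic acid
Product: 3 (R)-5-(2-hydroxyethyl)-2,2,5-trimethyl-1,3-dioxolan-4-one
Conditions: BH3·SMe2, THF, 0 °C to rt; H2O
Reagents that add atoms: none
Why: Borane reduces the free carboxylic acid through its acyloxyborane much faster than the ester-like dioxolanone (chemoselective borane reduction), which should give the C8 primary alcohol.

Step 3
Reactants: 3 (R)-5-(2-hydroxyethyl)-2,2,5-trimethyl-1,3-dioxolan-4-one
Product: 4 (2R)-2,4-dihydroxy-N-methoxy-N,2-dimethylbutanamide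
Conditions: MeNH(OMe)·HCl, i-PrMgCl, THF, −20 to 0 °C; aq. NH4Cl
Reagents that add atoms: N,O-dimethylhydroxylamine hydrochloride, CNOC.Cl
Why: Weinreb amidation by the magnesium amide opens the activated dioxolanone at C1 and the expelled hemiketal loses acetone, which frees the tertiary C10 hydroxyl without touching the stereocentre.

Step 4
Reactants: 4 (2R)-2,4-dihydroxy-N-methoxy-N,2-dimethylbutanamide; 5 4-bromo-2-methylbut-1-ene
Product: 7 (3R)-1,3-dihydroxy-3,7-dimethyloct-7-en-4-one, via 3-methylbut-3-enylmagnesium bromide 6 (not isolated)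
Conditions: 5, Mg, THF, rt; then 4, THF, 0 °C; aq. NH4Cl
Reagents that add atoms: none
Why: Weinreb ketone synthesis, in which two equivalents of 6 deprotonate the hydroxyls and a third adds once because the N-methoxy chelate holds the tetrahedral intermediate until work-up, should form the C1–C2 bond and bring in C2–C4 and C15.

Step 5
Reactants: 7 (3R)-1,3-dihydroxy-3,7-dimethyloct-7-en-4-one
Product: 8 (3R)-3-hydroxy-3,7-dimethyl-4-oxooct-7-enal
Conditions: TEMPO (cat.), PhI(OAc)2, CH2Cl2, rt
Reagents that add atoms: none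
Why: The TEMPO oxoammonium oxidation should convert only the primary alcohol into the aldehyde, since the tertiary alcohol has no carbinol hydrogen and the alkene is inert to it.

Step 6
Reactants: 9 acrolein; 10 methyl propiolate
Product: 12 methyl (4R)-4-hydroxyhex-5-en-2-ynoate, via methylzinc alkynylide 11 (not isolated)
Conditions: Me2Zn, ProPhenol ligand (cat., enantiomer that directs Si-face attack), toluene, 0 °C
Reagents that add atoms: none
Why: In this dinuclear zinc–ProPhenol asymmetric alkynylation of an enal the chiral Zn2 pocket should deliver the alkynylzinc 11 to the Si face of acrolein, which sets C6 as the 4R carbinol (reagent control).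

Step 7
Reactants: 12 methyl (4R)-4-hydroxyhex-5-en-2-ynoate
Product: 14 (5R)-5-ethenyl-3-(hydroxymethyl)-4-iodofuran-2(5H)-one, via open-chain iodo aldol adduct 13 (not isolated)
Conditions: MgI2, CH2O (monomeric, from paraformaldehyde), CH2Cl2, 0 °C to rt; H2O
Reagents that add atoms: magnesium iodide, [Mg+2].[I-].[I-]; formaldehyde, C=O
Why: In this halo-aldol (β-iodo Morita–Baylis–Hillman) reaction iodide adds to C7, the magnesium allenolate is hydroxymethylated at C11 on the iodine side, away from the branched C6 substituent, to give 13, whose C6 hydroxyl is cis to the ester and should lactonise (reversible iodide addition–elimination funnels any other alkene isomer to the lactone), while the C6 centre is not involved.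

Step 8
Reactants: 14 (5R)-5-ethenyl-3-(hydroxymethyl)-4-iodofuran-2(5H)-one
Product: 15 [(5R)-5-ethenyl-4-iodo-2-oxo-2,5-dihydrofuran-3-yl]methyl acetate
Conditions: Ac2O, pyridine, CH2Cl2, 0 °C
Reagents that add atoms: acetic anhydride, CC(=O)OC(C)=O
Why: Pyridine-mediated O-acetylation of the primary allylic alcohol installs the C13 acetate under conditions too weakly basic to deprotonate H-6.

Step 9
Reactants: 8 (3R)-3-hydroxy-3,7-dimethyl-4-oxooct-7-enal; 15 [(5R)-5-ethenyl-4-iodo-2-oxo-2,5-dihydrofuran-3-yl]methyl acetate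
Product: 17 [(5R)-4-[(1S,3R)-1,3-dihydroxy-3,7-dimethyl-4-oxooct-7-en-1-yl]-5-ethenyl-2-oxo-2,5-dihydrofuran-3-yl]methyl acetate, via alkenylchromium dichloride 16 (not isolated)
Conditions: CrCl2, NiCl2 (cat.), chiral oxazoline–sulfonamide ligand, Et3N (premixed with CrCl2 and ligand), THF, rt; H2O
Reagents that add atoms: none
Why: In this Nozaki–Hiyama–Kishi coupling nickel inserts into the C7–I bond and transmetallation gives the alkenylchromium 16, which should add to the aldehyde only (the hindered C1 ketone, the esters and the free tertiary alcohol are tolerated), and the chiral sulfonamide bound to chromium selects the aldehyde face that gives the 8S alcohol.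

Step 10
Reactants: 17 [(5R)-4-[(1S,3R)-1,3-dihydroxy-3,7-dimethyl-4-oxooct-7-en-1-yl]-5-ethenyl-2-oxo-2,5-dihydrofuran-3-yl]methyl acetate
Product: 18 (1S,3R)-1-[(2R)-4-(acetoxymethyl)-2-ethenyl-5-oxo-2,5-dihydrofuran-3-yl]-3-hydroxy-3,7-dimethyl-4-oxooct-7-en-1-yl propanoate
Conditions: (EtCO)2O, pyridine, DMAP (cat.), CH2Cl2, 0 °C
Reagents that add atoms: propanoic anhydride, CCC(=O)OC(=O)CC
Why: DMAP-catalysed acylation should esterify the secondary allylic C8 alcohol with retention and leave the far more hindered tertiary C10 alcohol.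

Step 11
Reactants: 18 (1S,3R)-1-[(2R)-4-(acetoxymethyl)-2-ethenyl-5-oxo-2,5-dihydrofuran-3-yl]-3-hydroxy-3,7-dimethyl-4-oxooct-7-en-1-yl propanoate
Product: 19 (1S,3R)-3-acetoxy-1-[(2R)-4-(acetoxymethyl)-2-ethenyl-5-oxo-2,5-dihydrofuran-3-yl]-3,7-dimethyl-4-oxooct-7-en-1-yl propanoate
Conditions: Ac2O, TMSOTf (cat.), CH2Cl2, −40 °C
Reagents that add atoms: acetic anhydride, CC(=O)OC(C)=O
Why: Silyl triflate catalysed acetylation should acylate the hindered tertiary α-ketol hydroxyl at low temperature without base, so that H-6 of the γ-vinylbutenolide is not at risk.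

Step 12
Reactants: 19 (1S,3R)-3-acetoxy-1-[(2R)-4-(acetoxymethyl)-2-ethenyl-5-oxo-2,5-dihydrofuran-3-yl]-3,7-dimethyl-4-oxooct-7-en-1-yl propanoate
Product: 20 (4Z,6R,8S,10R)-10,13-diacetoxy-1-oxo-8-(propanoyloxy)germacra-4,7(11)-dien-12,6-olide
Conditions: Hoveyda–Grubbs II (cat.), 1,4-benzoquinone (cat.), toluene (1 mM), 80 °C
Reagents that add atoms: none
Why: Ring-closing olefin metathesis: the ruthenium alkylidene initiates at the monosubstituted C5 vinyl group on C6, the new carbene adds to the 1,1-disubstituted C4=CH2 alkene through a ruthenacyclobutane and releases ethene, so the C4=C5 bond and the ten-membered carbocycle form in one turnover. The closest known reaction type is RCM to medium-ring trisubstituted cycloalkenes, including ten-membered germacranolide-type carbocycles. The only ring closed is the ten-membered carbocycle C1–C10, by metathesis between the two chain termini; the butenolide is already in place. No stereocentre is created, but the alkene geometry is: a ten-membered ring accommodates a trisubstituted alkene most easily with C3 and C6 cis, so the 4Z isomer is expected from ring strain, and this is the geometry the following syn-dihydroxylation and inversion need. The step needs ring closure over cross-metathesis oligomerisation and must leave the tetrasubstituted, electron-poor C7=C11 alkene and the allylic H-6 alone; the first is secured by high dilution together with the rigid butenolide (C6, C7), the C1 carbonyl and the quaternary C10, which restrict the chain between the termini, the second by the inertness of tetrasubstituted enoates to ruthenium carbenes and by benzoquinone, which suppresses Ru–H alkene migration.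

Step 13
Reactants: 20 (4Z,6R,8S,10R)-10,13-diacetoxy-1-oxo-8-(propanoyloxy)germacra-4,7(11)-dien-12,6-olide
Product: 21 (4R,5S,6S,8S,10R)-10,13-diacetoxy-4,5-dihydroxy-1-oxo-8-(propanoyloxy)germacr-7(11)-en-12,6-olide
Conditions: OsO4 (cat.), (DHQ)2PHAL (cat.), NMO, acetone/H2O, 0 °C
Reagents that add atoms: osmium tetroxide, O=[Os](=O)(=O)=O; N-methylmorpholine N-oxide, C[N+]1([O-])CCOCC1; water, O
Why: Ligand-accelerated catalytic osmium dihydroxylation adds two oxygens syn to the only electron-rich alkene, and with H-5 in the most hindered quadrant of the AD mnemonic the DHQ-derived ligand should direct osmium to the face that gives the 4R,5S diol, the tetrasubstituted butenolide alkene being inert.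

Step 14
Reactants: 21 (4R,5S,6S,8S,10R)-10,13-diacetoxy-4,5-dihydroxy-1-oxo-8-(propanoyloxy)germacr-7(11)-en-12,6-olide
Product: 22 CNP0285168.1, (4R,5R,6S,8S,10R)-10,13-diacetoxy-4,5-epoxy-1-oxo-8-(propanoyloxy)germacr-7(11)-en-12,6-olide
Conditions: PPh3, DIAD, toluene, 0 °C to rt
Reagents that add atoms: none
Why: In this Mitsunobu cyclodehydration the secondary C5 hydroxyl is activated as its oxyphosphonium ion and displaced by the tertiary C4 oxygen in a 3-exo-tet SN2 closure, which should invert C5 (S to R), retain C4 and so give the trans-oxirane under neutral conditions that spare H-6 and the esters.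

**Compound list**

1 | (R)-citramalic acid, (2R)-2-hydroxy-2-methylbutanedioic acid | OC(=O)C[C@@](C)(O)C(=O)O | starting material
2 | (R)-2-(2,2,4-trimethyl-5-oxo-1,3-dioxolan-4-yl)acetic acid | OC(=O)C[C@@]1(C)OC(C)(C)OC1=O | intermediate
3 | (R)-5-(2-hydroxyethyl)-2,2,5-trimethyl-1,3-dioxolan-4-one | OCC[C@@]1(C)OC(C)(C)OC1=O | intermediate
4 | (2R)-2,4-dihydroxy-N-methoxy-N,2-dimethylbutanamide | OCC[C@@](C)(O)C(=O)N(C)OC | intermediate
5 | 4-bromo-2-methylbut-1-ene | CC(=C)CCBr | starting material
6 | 3-methylbut-3-enylmagnesium bromide | CC(=C)CC[Mg]Br | intermediate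
7 | (3R)-1,3-dihydroxy-3,7-dimethyloct-7-en-4-one | OCC[C@@](C)(O)C(=O)CCC(C)=C | intermediate
8 | (3R)-3-hydroxy-3,7-dimethyl-4-oxooct-7-enal | O=CC[C@@](C)(O)C(=O)CCC(C)=C | intermediate
9 | acrolein | C=CC=O | starting material
10 | methyl propiolate | C#CC(=O)OC | starting material
11 | methyl 3-(methylzincio)prop-2-ynoate | C[Zn]C#CC(=O)OC | intermediate
12 | methyl (4R)-4-hydroxyhex-5-en-2-ynoate | C=C[C@@H](O)C#CC(=O)OC | intermediate
13 | methyl (2E,4R)-4-hydroxy-2-(hydroxymethyl)-3-iodohexa-2,5-dienoate | C=C[C@@H](O)/C(I)=C(/CO)C(=O)OC | intermediate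
14 | (5R)-5-ethenyl-3-(hydroxymethyl)-4-iodofuran-2(5H)-one | C=C[C@H]1OC(=O)C(CO)=C1I | intermediate
15 | [(5R)-5-ethenyl-4-iodo-2-oxo-2,5-dihydrofuran-3-yl]methyl acetate | C=C[C@H]1OC(=O)C(COC(C)=O)=C1I | intermediate
16 | dichloro[(2R)-4-(acetoxymethyl)-2-ethenyl-5-oxo-2,5-dihydrofuran-3-yl]chromium(III) | C=C[C@H]1OC(=O)C(COC(C)=O)=C1[Cr](Cl)Cl | intermediate
17 | [(5R)-4-[(1S,3R)-1,3-dihydroxy-3,7-dimethyl-4-oxooct-7-en-1-yl]-5-ethenyl-2-oxo-2,5-dihydrofuran-3-yl]methyl acetate | O[C@@H](C[C@@](C)(O)C(=O)CCC(C)=C)C1=C(COC(C)=O)C(=O)O[C@@H]1C=C | intermediate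
18 | (1S,3R)-1-[(2R)-4-(acetoxymethyl)-2-ethenyl-5-oxo-2,5-dihydrofuran-3-yl]-3-hydroxy-3,7-dimethyl-4-oxooct-7-en-1-yl propanoate | CCC(=O)O[C@@H](C[C@@](C)(O)C(=O)CCC(C)=C)C1=C(COC(C)=O)C(=O)O[C@@H]1C=C | intermediate
19 | (1S,3R)-3-acetoxy-1-[(2R)-4-(acetoxymethyl)-2-ethenyl-5-oxo-2,5-dihydrofuran-3-yl]-3,7-dimethyl-4-oxooct-7-en-1-yl propanoate | CCC(=O)O[C@@H](C[C@@](C)(OC(C)=O)C(=O)CCC(C)=C)C1=C(COC(C)=O)C(=O)O[C@@H]1C=C | intermediate
20 | (4Z,6R,8S,10R)-10,13-diacetoxy-1-oxo-8-(propanoyloxy)germacra-4,7(11)-dien-12,6-olide | CCC(=O)O[C@H]1C[C@@](C)(OC(C)=O)C(=O)CC/C(C)=C\[C@H]2OC(=O)C(COC(C)=O)=C12 | intermediate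
21 | (4R,5S,6S,8S,10R)-10,13-diacetoxy-4,5-dihydroxy-1-oxo-8-(propanoyloxy)germacr-7(11)-en-12,6-olide | CCC(=O)O[C@H]1C[C@@](C)(OC(C)=O)C(=O)CC[C@@](C)(O)[C@@H](O)[C@H]2OC(=O)C(COC(C)=O)=C12 | intermediate
22 | CNP0285168.1, (4R,5R,6S,8S,10R)-10,13-diacetoxy-4,5-epoxy-1-oxo-8-(propanoyloxy)germacr-7(11)-en-12,6-olide | CCC(=O)O[C@H]1C[C@@](C)(OC(C)=O)C(=O)CC[C@@]2(C)O[C@@H]2[C@H]2OC(=O)C(COC(C)=O)=C12 | target

**Count and risks**

Total steps: 14. Longest linear sequence: 11 (steps 1–5, then 9–14); the butenolide branch (steps 6–8) joins at step 9.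

Step 12. The ruthenium carbene may be consumed by cross-metathesis between two molecules (oligomerisation), or the ring may close with E geometry, which the dihydroxylation and inversion would turn into the wrong oxirane diastereomer. Fallback: accept the E ring and change the way oxygen is added. Setting out from 19, the closure is taken to (4E,6R,8S,10R)-10,13-diacetoxy-1-oxo-8-(propanoyloxy)germacra-4,7(11)-dien-12,6-olide F1, which is epoxidised directly with dimethyldioxirane in acetone at 0 °C. Syn oxygen transfer to the outer face of the E-alkene, the inner face being blocked by the ring, should give 22, where the route is rejoined; steps 13 and 14 are then not needed.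

Step 7. The magnesium allenolate may be protonated before it meets formaldehyde, or the Lewis acid may ionise the doubly allylic C6–O bond, so that C13 is not installed or C6 is scrambled. Fallback without a halo-aldol: setting out from 12, gold(I)-catalysed hydration of the ynoate with lactonisation gives the tetronic acid (5R)-5-ethenyl-4-hydroxyfuran-2(5H)-one F2. Vilsmeier–Haack bromoformylation (PBr3, DMF) gives (5R)-4-bromo-5-ethenyl-2-oxo-2,5-dihydrofuran-3-carbaldehyde F3. Luche reduction (NaBH4, CeCl3, MeOH, −78 °C) gives (5R)-4-bromo-5-ethenyl-3-(hydroxymethyl)furan-2(5H)-one F4, and acetylation (Ac2O, pyridine) gives [(5R)-4-bromo-5-ethenyl-2-oxo-2,5-dihydrofuran-3-yl]methyl acetate F5. F5 takes the place of 15 in the Ni/Cr coupling with 8 and the route is rejoined at 17.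

Step 9. The chiral ligand may fail to control the face of the aldehyde against the hindered, tetrasubstituted alkenylchromium, so that both C8 epimers form. Fallback: setting out from 8 and 15, the coupling is run without the ligand and the epimers are separated. 17 continues through step 10. The epimer [(5R)-4-[(1R,3R)-1,3-dihydroxy-3,7-dimethyl-4-oxooct-7-en-1-yl]-5-ethenyl-2-oxo-2,5-dihydrofuran-3-yl]methyl acetate F6 is esterified with propanoic acid under Mitsunobu conditions (PPh3, DIAD, THF, 0 °C), which inverts C8 and should give the same propanoate 18, where the route is rejoined.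

**Further compounds**

F1 | step 12 | (4E,6R,8S,10R)-10,13-diacetoxy-1-oxo-8-(propanoyloxy)germacra-4,7(11)-dien-12,6-olide | CCC(=O)O[C@H]1C[C@@](C)(OC(C)=O)C(=O)CC/C(C)=C/[C@H]2OC(=O)C(COC(C)=O)=C12
F2 | step 7 | (5R)-5-ethenyl-4-hydroxyfuran-2(5H)-one | C=C[C@H]1OC(=O)C=C1O
F3 | step 7 | (5R)-4-bromo-5-ethenyl-2-oxo-2,5-dihydrofuran-3-carbaldehyde | C=C[C@H]1OC(=O)C(C=O)=C1Br
F4 | step 7 | (5R)-4-bromo-5-ethenyl-3-(hydroxymethyl)furan-2(5H)-one | C=C[C@H]1OC(=O)C(CO)=C1Br
F5 | step 7 | [(5R)-4-bromo-5-ethenyl-2-oxo-2,5-dihydrofuran-3-yl]methyl acetate | C=C[C@H]1OC(=O)C(COC(C)=O)=C1Br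
F6 | step 9 | [(5R)-4-[(1R,3R)-1,3-dihydroxy-3,7-dimethyl-4-oxooct-7-en-1-yl]-5-ethenyl-2-oxo-2,5-dihydrofuran-3-yl]methyl acetate | O[C@H](C[C@@](C)(O)C(=O)CCC(C)=C)C1=C(COC(C)=O)C(=O)O[C@@H]1C=C
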